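**Limiting reagent.** The ratio of protic impurity to substrate is 0.300. So even if the impurity quenches its full share of partner, 1.70 equiv of partner remain per substrate, and substrate is the limiting reagent. Its balance reads: c_substrate + c_intermediate + c_product = what has been fed, which at the end is the whole charge.

| flask | substrate | partner | protic impurity | free catalyst | second catalyst | remark | time |
|---|---|---|---|---|---|---|---|
| Tuesday's | 0.17 M (fed, over 3.0 min) | 2 equiv | 0.051 M | 0.2 mol% | 0.82 mol% | run made earlier |  |
| Wednesday's | 0.17 M (fed, over 3.0 min) | 2 equiv | 0.051 M | 0.2 mol% | 12 mol% | run made earlier |  |
| autumn | 0.17 M (fed, over 3.0 min) | 2.00 equiv | 0.0510 M | 0.2 mol% | 0.6 mol% |  | 3.0 min |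
| summer | 0.17 M (fed, over 3.0 min) | 2.00 equiv | 0.0510 M | 0.2 mol% | 1.2 mol% |  | 3.0 min |
| dawn | 0.17 M (fed, over 3.0 min) | 2.00 equiv | 0.0510 M | 0.2 mol% | 2.5 mol% |  | 3.0 min |
| noon | 0.17 M (fed, over 3.0 min) | 2.00 equiv | 0.0510 M | 0.2 mol% | 5 mol% |  | 3.0 min |
| dusk | 0.17 M (fed, over 3.0 min) | 2.00 equiv | 0.0510 M | 0.2 mol% | 10 mol% |  | 3.0 min |

| run | time / s | intermediate / % | product / % |
|---|---|---|---|
| Tuesday's | 25.0 | 0 | 0 |
| Tuesday's | 50.0 | 5 | 0 |
| Tuesday's | 60.0 | 9 | 0 |
| Tuesday's | 90.0 | 16 | 1 |
| Wednesday's | 12.0 | 2 | 6 |
| Wednesday's | 30.0 | 4 | 0 |
| Wednesday's | 60.0 | 7 | 3 |
| Wednesday's | 90.0 | 14 | 2 |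

(scatter of a reading: 2 percentage points)

- what may be going on: substrate + free catalyst -> free catalyst + intermediate; partner + protic impurity -> quenched reagent; partner + second catalyst + intermediate -> second catalyst + product
- percentages count the whole charge, also what has not yet gone in
- "hardly changes" means that all values lie within two and a half points (for a concentration: within two and a half percent of the largest)

1. amount of intermediate at the end, in percent of the substrate charged for autumn, summer, dawn, noon, dusk, in this order
2. how that number moves from the first to the last of them (rises all the way / rises, then falls / falls, then rises / hardly changes / falls all the way)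

**Reading the step.** In the proposed scheme, second catalyst has no part in the first step, so intermediate plus product should not depend on its loading. At 90.0 s that sum reads 17.0% on Tuesday and 16.0% on Wednesday. The mean, 16.5%, carries the scatter of one reading. With steady feed and a constant pseudo-first-order constant κ, the fraction of the fed substrate that has reacted is 1 − (1 − e^(−u))/u, with u = κt, which is close to (u/2)/(1 + u/3). At that time half of the charge is in, so κ reads 0.00940 /s, or 0.00799 /s to 0.0109 /s within one scatter.

**The ceiling.** This gives 51.8% for the passed share, the part of the whole charge that has left the substrate by the end of the feed. The range is 47.0% to 56.2%. Intermediate cannot exceed the passed share, so 56.2% is our ceiling for autumn and dusk alike.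

**The floor.** Wednesday's product at 90.0 s, taken two scatters high, is 6.00%. We take product to grow with the loading and with the area under intermediate, and that area to lie below the area under the passed share, which grows 6.71-fold up to 3.0 min. Wednesday's figure has to be corrected before it is scaled down: if product's part of the passed share rises with time, Wednesday's intermediate up to 90.0 s stood at 63.6% of the passed share or more, so we divide by that. Our limit for product is then 3.16% in autumn and 52.7% in dusk. The floor for autumn is therefore 43.8%, but the limit for dusk stands above the low passed share of 47.0%, so this reckoning gives dusk no floor above zero. We expect a fall from autumn to dusk, since the passed share stays put while product rises.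

**The result.** The forecast runs from 51% to 39%, "Intermediate therefore falls slowly", inside the autumn bracket and below the ceiling for dusk. The flask gives 53.8%, 51.7%, 47.5%, 41.0% and 32.0%, so the row falls all the way, with autumn inside its bracket and dusk below the ceiling.

    substrate + free catalyst → free catalyst + intermediate (k = 32.0 /M/s)
    partner + protic impurity → quenched reagent (k = 0.120 /M/s)
    partner + second catalyst + intermediate → second catalyst + product (k = 2.10 /M²/s)

**Passed share again.** Autumn ends with intermediate plus product at 56.1% and dusk at 56.2%, beside our reckoned 51.8% with its upper value 56.2%. In autumn, the half-life of intermediate by the second step alone, with the other concentrations as charged, is 16 min, longer than the 3.0 min of the run. At that time autumn holds 2.30% product and dusk holds 24.2%.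

Readings and results were computed on assumed constants.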